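The route rests on cutting the C1–C8a bond of quinone ring B (C1, C2, C3, C4, C4a, C8a). Nature forms this bond when the oxidised C3 methyl of geranylhydroquinone closes onto the hydroquinone ring. One intramolecular Friedel–Crafts acylation joins a carboxyl carbon (C1) to the only free ortho carbon (C8a) of a 2,5-dimethoxyphenyl ring. This closes ring B and, by enolisation, gives a 1-naphthol whose open C4 position invites para-oxidation to the quinone. The precursor is a Z-configured 4-aryl-but-2-enoic acid that already bears the (R)-silyloxy prenyl side chain on C2. Its stereocentre comes from an asymmetric transfer hydrogenation and its alkene geometry from a trans-hydrostannation.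

Key step: step 10

Remarks on the chemistry
- Numbering: naphthalene numbering of the target is used. Ring A is C4a, C5, C6, C7, C8, C8a and ring B is as above. Side-chain carbons are primed.
- Assumption: the target SMILES reads as R at C1′ (shikonin series). The priority order O > sp2 or sp carbon > CH2 > H holds in every chiral intermediate, so the descriptor stays R throughout. The naphthazarin tautomers interconvert fast, so the tautomer drawn stands for the compound.
- Geometry check: in the Z acid the carboxyl and arylmethyl groups are cis. Trans addition of H and Sn to the alkyne, followed by retentive carbonylation, delivers exactly this arrangement.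
- Choices that keep risk out of the flanking steps:
  - (a) The stereocentre is set on a silyl ynone before the benzyl group is attached, so no ketone ever flanks a benzylic propargylic CH2.
  - (b) The ester is hydrolysed while the hydroxyl group is still free, so no leaving group sits next to a possible dienolate.
  - (c) After ring closure C1′ becomes benzylic and ortho to a naphthol. Excess anhydride therefore caps O1 until the acid is neutralised.
  - (d) The methyl ethers on O5 and O8 are kept because they activate C8a and tolerate the acylating medium.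
  - (e) The final reduction uses a self-limiting reductant, so the ester is not expelled from an over-reduced nucleus.

Step 1
Reactants: 1 4-methylpent-3-enoic acid
Product: 3 N-methoxy-N,4-dimethylpent-3-enamide, via acyl imidazolide 2 (not isolated)
Conditions: 1,1'-carbonyldiimidazole, CH2Cl2, 0 °C → rt; then MeNH(OMe)·HCl, rt
Reagents that add atoms: N,O-dimethylhydroxylamine hydrochloride, CNOC.Cl
Why: Amide formation through the acyl imidazolide needs no added base, so the β,γ-alkene should not slip into conjugation, and it supplies the amide for a Weinreb ketone synthesis.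

Step 2
Reactants: 3 N-methoxy-N,4-dimethylpent-3-enamide; 4 ethynyltrimethylsilane
Product: 6 6-methyl-1-(trimethylsilyl)hept-5-en-1-yn-3-one, via lithium acetylide 5 (not isolated)
Conditions: 4, n-BuLi, THF, −78 °C; then 3, −78 → −20 °C; inverse quench into cold 1 M HCl
Reagents that add atoms: none
Why: Weinreb ketone synthesis, in which the N-methoxy-N-methylamide accepts a single acetylide and releases the ketone only on the acidic quench, which also protonates the liberated amine before it can add to the ynone.

Step 3
Reactants: 6 6-methyl-1-(trimethylsilyl)hept-5-en-1-yn-3-one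
Product: 7 (3R)-6-methyl-1-(trimethylsilyl)hept-5-en-1-yn-3-ol
Conditions: Ru[(R,R)-TsNCH(Ph)CH(Ph)NH](p-cymene) (1 mol %), i-PrOH, 25 °C
Reagents that add atoms: none
Why: Noyori asymmetric transfer hydrogenation of an alkynyl ketone, in which the (R,R)-configured ruthenium amide tells the alkynyl flank from the alkyl flank and should deliver hydride to the face that gives the (R)-propargylic alcohol, while the base-free medium leaves the acidic C4 methylene and the alkene in place; this sets the only stereocentre of the target.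

Step 4
Reactants: 7 (3R)-6-methyl-1-(trimethylsilyl)hept-5-en-1-yn-3-ol
Product: 8 (3R)-6-methylhept-5-en-1-yn-3-ol
Conditions: K2CO3 (0.2 equiv), MeOH, 0 °C → rt
Reagents that add atoms: none
Why: Methoxide-catalysed protiodesilylation of an alkynylsilane, which touches neither the carbinol centre nor the alkene.

Step 5
Reactants: 8 (3R)-6-methylhept-5-en-1-yn-3-ol; 9 2,5-dimethoxybenzyl chloride
Product: 11 (4R)-1-(2,5-dimethoxyphenyl)-7-methyloct-6-en-2-yn-4-ol, via benzyl iodide 10 (not isolated)
Conditions: CuI (20 mol %), NaI (1.1 equiv), K2CO3 (1.5 equiv), DMF, rt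
Reagents that add atoms: none
Why: Finkelstein exchange followed by copper-catalysed alkynylation of the benzylic halide, run at room temperature with a weak carbonate base that tolerates the free alcohol, leaves the stereocentre alone and should be too mild to isomerise the skipped aryl alkyne to an allene.

Step 6
Reactants: 11 (4R)-1-(2,5-dimethoxyphenyl)-7-methyloct-6-en-2-yn-4-ol
Product: 12 (2Z,4R)-1-(2,5-dimethoxyphenyl)-7-methyl-3-(tributylstannyl)octa-2,6-dien-4-ol
Conditions: Bu3SnH (1.1 equiv, slow addition), [Cp*RuCl]4 (2 mol %), CH2Cl2, rt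
Reagents that add atoms: tributyltin hydride, CCCC[SnH](CCCC)CCCC
Why: Ruthenium-catalysed trans-hydrostannation, in which a hydrogen bond from the propargylic OH to the chloride ligand steers tin to the proximal alkyne carbon (future C2) and H and Sn add to opposite sides, which places tin cis to the arylmethyl group.

Step 7
Reactants: 12 (2Z,4R)-1-(2,5-dimethoxyphenyl)-7-methyl-3-(tributylstannyl)octa-2,6-dien-4-ol
Product: 13 methyl (2Z)-4-(2,5-dimethoxyphenyl)-2-[(1R)-1-hydroxy-4-methylpent-3-enyl]but-2-enoate
Conditions: CO (1 atm), Pd(OAc)2 (5 mol %), Ph3As (10 mol %), 1,4-benzoquinone (1.5 equiv), CF3CO2H (20 mol %), MeOH, rt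
Reagents that add atoms: carbon monoxide, [C-]#[O+]; methanol, CO
Why: Oxidative methoxycarbonylation of an alkenylstannane (a Stille-type carbonylation on divalent palladium with benzoquinone as terminal oxidant), in which the free neighbouring hydroxyl group assists tin-to-palladium transfer and the geometry is retained, so the ester carbon (future C1) ends up cis to the arylmethyl group.

Step 8
Reactants: 13 methyl (2Z)-4-(2,5-dimethoxyphenyl)-2-[(1R)-1-hydroxy-4-methylpent-3-enyl]but-2-enoate
Product: 14 (2Z)-4-(2,5-dimethoxyphenyl)-2-[(1R)-1-hydroxy-4-methylpent-3-enyl]but-2-enoic acid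
Conditions: LiOH, THF/MeOH/H2O, 0 °C → rt; 1 M HCl to pH 4, 0 °C
Reagents that add atoms: lithium hydroxide, [Li+].[OH-]
Why: Saponification of a hydroxyalkyl acrylate-type ester carried out on the free alcohol, so that no nucleofuge sits β to a possible dienolate and the carboxylate, once formed, resists γ-deprotonation, which protects both the Z geometry and C1′.

Step 9
Reactants: 14 (2Z)-4-(2,5-dimethoxyphenyl)-2-[(1R)-1-hydroxy-4-methylpent-3-enyl]but-2-enoic acid
Product: 16 (2Z)-4-(2,5-dimethoxyphenyl)-2-[(1R)-1-(tert-butyldimethylsilyloxy)-4-methylpent-3-enyl]but-2-enoic acid, via silyl ester 15 (not isolated)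
Conditions: TBSOTf (2.5 equiv), 2,6-lutidine, CH2Cl2, 0 °C; then K2CO3, MeOH/THF/H2O, rt; 1 M HCl to pH 4–5, 0 °C
Reagents that add atoms: tert-butyldimethylsilyl trifluoromethanesulfonate, CC(C)(C)[Si](C)(C)OS(=O)(=O)C(F)(F)F
Why: Exhaustive O-silylation with a silyl triflate followed by selective solvolysis of the far more labile silyl ester, the standard way to silylate a hydroxy acid, with no bond to C1′ broken.

Step 10
Reactants: 16 (2Z)-4-(2,5-dimethoxyphenyl)-2-[(1R)-1-(tert-butyldimethylsilyloxy)-4-methylpent-3-enyl]but-2-enoic acid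
Product: 20 2-[(1R)-1-(tert-butyldimethylsilyloxy)-4-methylpent-3-enyl]-5,8-dimethoxynaphthalen-1-ol, via acyl trifluoroacetate 17 (not isolated), via 4H-naphthalen-1-one 18 (not isolated), via naphthyl trifluoroacetate 19 (not isolated)
Conditions: (CF3CO)2O (3 equiv), CH2Cl2 (0.02 M), −20 → 0 °C; then cannulate into MeOH/Et3N, −20 °C → rt
Reagents that add atoms: none
Why: The anhydride turns the acid into acyl trifluoroacetate 17, whose carbonyl carbon (future C1), as such or as the acylium ion it releases, is attacked by the arene carbon lying ortho to the side chain and ortho to a methoxy group (future C8a), and proton loss gives ketone 18, which enolises at once to the aromatic naphthol. The closest known reaction type is the intramolecular Friedel–Crafts acylation of 4-arylbutanoic and 4-arylbutenoic acids under anhydride activation, for example the closure of 4-(2,5-dimethoxyphenyl)butanoic acid to 5,8-dimethoxy-1-tetralone. Ring B closes in a 6-exo-trig mode at the anhydride carbonyl (6-exo-dig if the free acylium ion reacts), with the arene bond C4a–C8a lying inside the new ring. No stereocentre is formed, and C1′ should keep its R configuration because its C–O bond sits on an electron-poor alkene before closure and because the excess anhydride caps O1 as trifluoroacetate 19 afterwards, which holds back ionisation towards an ortho-quinone methide until the amine quench has removed the acid and methanol has released the naphthol. Site selectivity is built into the substrate, since the second ortho carbon carries a methoxy group and only the Z alkene fixed in step 6 brings the carboxyl group within bonding distance of the ring. Chemoselectivity over the prenyl alkene rests on the preorganised six-membered transition state and the irreversible aromatisation, supported by low temperature and high dilution, which keep the liberated acid too weak to protonate the alkene or the silyl ether.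

Step 11
Reactants: 20 2-[(1R)-1-(tert-butyldimethylsilyloxy)-4-methylpent-3-enyl]-5,8-dimethoxynaphthalen-1-ol
Product: 21 2-[(1R)-1-(tert-butyldimethylsilyloxy)-4-methylpent-3-enyl]-5,8-dimethoxynaphthalene-1,4-dione
Conditions: (KSO3)2NO (2.5 equiv), aq. KH2PO4, acetone, 0 °C → rt
Reagents that add atoms: potassium nitrosodisulfonate, [K+].[K+].[O]N(S(=O)(=O)[O-])S(=O)(=O)[O-]
Why: Teuber oxidation, in which one nitrosodisulfonate radical removes the phenolic hydrogen and a second delivers oxygen to the free para carbon C4 (C2 is blocked), at near-neutral pH that spares the silyl ether, the prenyl alkene and the dimethoxy ring A.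

Step 12
Reactants: 21 2-[(1R)-1-(tert-butyldimethylsilyloxy)-4-methylpent-3-enyl]-5,8-dimethoxynaphthalene-1,4-dione
Product: 22 2-[(1R)-1-hydroxy-4-methylpent-3-enyl]-5,8-dimethoxynaphthalene-1,4-dione
Conditions: HF·pyridine, pyridine/THF, 0 °C → rt
Reagents that add atoms: none
Why: Fluoride-driven silyl ether cleavage in a buffered, weakly acidic medium that avoids basic fluoride at the quinone, with C1′ now attached to an electron-poor ring and therefore not prone to ionise.

Step 13
Reactants: 23 3-hydroxy-3-methylbutanoic acid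
Product: 25 3-acetoxy-3-methylbutanoic acid, via mixed acetic anhydride 24 (not isolated)
Conditions: Ac2O (3 equiv), Sc(OTf)3 (1 mol %), MeCN, −20 → 0 °C; then H2O/THF, rt
Reagents that add atoms: acetic anhydride, CC(=O)OC(C)=O
Why: Lewis acid catalysed acetylation of a tertiary alcohol at low temperature, where elimination is slow, followed by mild hydrolysis of the carboxylic anhydride that forms alongside.

Step 14
Reactants: 22 2-[(1R)-1-hydroxy-4-methylpent-3-enyl]-5,8-dimethoxynaphthalene-1,4-dione; 25 3-acetoxy-3-methylbutanoic acid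
Product: 26 (1R)-1-(5,8-dimethoxy-1,4-dioxo-1,4-dihydronaphthalen-2-yl)-4-methylpent-3-enyl 3-acetoxy-3-methylbutanoate
Conditions: DCC (1.3 equiv), DMAP (0.1 equiv), CH2Cl2, 0 °C → rt
Reagents that add atoms: none
Why: Steglich esterification, an acyl transfer to oxygen that retains the configuration at C1′, run cold with little DMAP to limit E1cB loss of acetate from the activated β-acetoxy acyl group.

Step 15
Reactants: 26 (1R)-1-(5,8-dimethoxy-1,4-dioxo-1,4-dihydronaphthalen-2-yl)-4-methylpent-3-enyl 3-acetoxy-3-methylbutanoate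
Product: 28 (1R)-1-(5,8-dihydroxy-1,4-dioxo-1,4-dihydronaphthalen-2-yl)-4-methylpent-3-enyl 3-acetoxy-3-methylbutanoate (target), via naphthalenetetrone 27 (not isolated)
Conditions: AgO (4 equiv), 6 M HNO3, 1,4-dioxane, 0 °C → rt, 10 min; CHCl3 extraction; then aq. L-ascorbic acid, 0 °C
Reagents that add atoms: water, O
Why: Oxidative demethylation of a hydroquinone dimethyl ether with AgO and HNO3, the oxidant strong enough for a ring A deactivated by the quinone, carried out with O1′ acylated so that the carbinol is shielded, followed by a two-electron reduction with ascorbic acid, which should reduce the tetrone but not the naphthazarin and so avoids reductive loss of the ester.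

Compound list
1 | 4-methylpent-3-enoic acid | CC(C)=CCC(=O)O | starting material
2 | 1-(1H-imidazol-1-yl)-4-methylpent-3-en-1-one | CC(C)=CCC(=O)n1ccnc1 | intermediate (not isolated)
3 | N-methoxy-N,4-dimethylpent-3-enamide | CC(C)=CCC(=O)N(C)OC | intermediate
4 | ethynyltrimethylsilane | C#C[Si](C)(C)C | starting material
5 | lithium (trimethylsilyl)acetylide | [Li]C#C[Si](C)(C)C | intermediate (not isolated)
6 | 6-methyl-1-(trimethylsilyl)hept-5-en-1-yn-3-one | CC(C)=CCC(=O)C#C[Si](C)(C)C | intermediate
7 | (3R)-6-methyl-1-(trimethylsilyl)hept-5-en-1-yn-3-ol | O[C@H](CC=C(C)C)C#C[Si](C)(C)C | intermediate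
8 | (3R)-6-methylhept-5-en-1-yn-3-ol | O[C@H](CC=C(C)C)C#C | intermediate
9 | 2,5-dimethoxybenzyl chloride | COc1ccc(OC)c(CCl)c1 | starting material
10 | 2,5-dimethoxybenzyl iodide | COc1ccc(OC)c(CI)c1 | intermediate (not isolated)
11 | (4R)-1-(2,5-dimethoxyphenyl)-7-methyloct-6-en-2-yn-4-ol | O[C@H](CC=C(C)C)C#CCc1cc(OC)ccc1OC | intermediate
12 | (2Z,4R)-1-(2,5-dimethoxyphenyl)-7-methyl-3-(tributylstannyl)octa-2,6-dien-4-ol | O[C@H](CC=C(C)C)/C([Sn](CCCC)(CCCC)CCCC)=C/Cc1cc(OC)ccc1OC | intermediate
13 | methyl (2Z)-4-(2,5-dimethoxyphenyl)-2-[(1R)-1-hydroxy-4-methylpent-3-enyl]but-2-enoate | O[C@H](CC=C(C)C)/C(C(=O)OC)=C/Cc1cc(OC)ccc1OC | intermediate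
14 | (2Z)-4-(2,5-dimethoxyphenyl)-2-[(1R)-1-hydroxy-4-methylpent-3-enyl]but-2-enoic acid | O[C@H](CC=C(C)C)/C(C(=O)O)=C/Cc1cc(OC)ccc1OC | intermediate
15 | tert-butyldimethylsilyl (2Z)-4-(2,5-dimethoxyphenyl)-2-[(1R)-1-(tert-butyldimethylsilyloxy)-4-methylpent-3-enyl]but-2-enoate | CC(C)(C)[Si](C)(C)O[C@H](CC=C(C)C)/C(C(=O)O[Si](C)(C)C(C)(C)C)=C/Cc1cc(OC)ccc1OC | intermediate (not isolated)
16 | (2Z)-4-(2,5-dimethoxyphenyl)-2-[(1R)-1-(tert-butyldimethylsilyloxy)-4-methylpent-3-enyl]but-2-enoic acid | CC(C)(C)[Si](C)(C)O[C@H](CC=C(C)C)/C(C(=O)O)=C/Cc1cc(OC)ccc1OC | intermediate (key-step precursor)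
17 | (2Z)-4-(2,5-dimethoxyphenyl)-2-[(1R)-1-(tert-butyldimethylsilyloxy)-4-methylpent-3-enyl]but-2-enoic trifluoroacetic anhydride | CC(C)(C)[Si](C)(C)O[C@H](CC=C(C)C)/C(C(=O)OC(=O)C(F)(F)F)=C/Cc1cc(OC)ccc1OC | intermediate (not isolated)
18 | 2-[(1R)-1-(tert-butyldimethylsilyloxy)-4-methylpent-3-enyl]-5,8-dimethoxy-4H-naphthalen-1-one | CC(C)(C)[Si](C)(C)O[C@H](CC=C(C)C)C1=CCc2c(OC)ccc(OC)c2C1=O | intermediate (not isolated)
19 | 2-[(1R)-1-(tert-butyldimethylsilyloxy)-4-methylpent-3-enyl]-5,8-dimethoxynaphthalen-1-yl trifluoroacetate | CC(C)(C)[Si](C)(C)O[C@H](CC=C(C)C)c1ccc2c(OC)ccc(OC)c2c1OC(=O)C(F)(F)F | intermediate (not isolated)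
20 | 2-[(1R)-1-(tert-butyldimethylsilyloxy)-4-methylpent-3-enyl]-5,8-dimethoxynaphthalen-1-ol | CC(C)(C)[Si](C)(C)O[C@H](CC=C(C)C)c1ccc2c(OC)ccc(OC)c2c1O | intermediate (key-step product)
21 | 2-[(1R)-1-(tert-butyldimethylsilyloxy)-4-methylpent-3-enyl]-5,8-dimethoxynaphthalene-1,4-dione | CC(C)(C)[Si](C)(C)O[C@H](CC=C(C)C)C1=CC(=O)c2c(OC)ccc(OC)c2C1=O | intermediate
22 | 2-[(1R)-1-hydroxy-4-methylpent-3-enyl]-5,8-dimethoxynaphthalene-1,4-dione | O[C@H](CC=C(C)C)C1=CC(=O)c2c(OC)ccc(OC)c2C1=O | intermediate
23 | 3-hydroxy-3-methylbutanoic acid | CC(C)(O)CC(=O)O | starting material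
24 | acetic 3-acetoxy-3-methylbutanoic anhydride | CC(=O)OC(C)(C)CC(=O)OC(C)=O | intermediate (not isolated)
25 | 3-acetoxy-3-methylbutanoic acid | CC(=O)OC(C)(C)CC(=O)O | intermediate
26 | (1R)-1-(5,8-dimethoxy-1,4-dioxo-1,4-dihydronaphthalen-2-yl)-4-methylpent-3-enyl 3-acetoxy-3-methylbutanoate | CC(=O)OC(C)(C)CC(=O)O[C@H](CC=C(C)C)C1=CC(=O)c2c(OC)ccc(OC)c2C1=O | intermediate
27 | (1R)-4-methyl-1-(1,4,5,8-tetraoxo-1,4,5,8-tetrahydronaphthalen-2-yl)pent-3-enyl 3-acetoxy-3-methylbutanoate | CC(=O)OC(C)(C)CC(=O)O[C@H](CC=C(C)C)C1=CC(=O)C2=C(C1=O)C(=O)C=CC2=O | intermediate (not isolated)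
28 | (1R)-1-(5,8-dihydroxy-1,4-dioxo-1,4-dihydronaphthalen-2-yl)-4-methylpent-3-enyl 3-acetoxy-3-methylbutanoate (CNP0153496.1) | CC(=O)OC(C)(C)CC(=O)O[C@H](CC=C(C)C)C1=CC(=O)c2c(O)ccc(O)c2C1=O | target

Total step count: 15. Longest linear sequence: 14 (steps 1–12, 14 and 15). Step 13 is a one-step branch.

Steps most likely to fail

1. Step 10 (key step).
- What may go wrong:
  - the activated acyl carbon is captured by the prenyl alkene instead of the arene;
  - the silyl ether is lost to the liberated acid;
  - C1′ ionises once the electron-rich naphthol has formed, with erosion of configuration.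
- Fallback (sets out from 8, returns at 21): ring B would be built without any acid by a Dötz benzannulation. This forges the same C1–C8a bond by ring closure of a chromium-bound vinylketene.
  - Alkynol 8 is silylated (TBSCl, imidazole, DMF) to (3R)-3-(tert-butyldimethylsilyloxy)-6-methylhept-5-en-1-yne F1.
  - Commercial 2-bromo-1,4-dimethoxybenzene is lithiated with n-BuLi, added to Cr(CO)6 and O-methylated with Me3OBF4. This gives the carbene complex (CO)5Cr=C(OMe)C6H3(OMe)2, pentacarbonyl[(2,5-dimethoxyphenyl)(methoxy)carbene]chromium F2.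
  - Heating F1 and F2 in THF at 50 °C should give 2-[(1R)-1-(tert-butyldimethylsilyloxy)-4-methylpent-3-enyl]-4,5,8-trimethoxynaphthalen-1-ol F3.
  - (NH4)2Ce(NO3)6 in MeCN/H2O at 0 °C then removes the chromium and oxidises the 4-methoxy-1-naphthol unit to quinone 21. Ring A is symmetrically substituted, so the regiochemistry of alkyne insertion has no bearing on the quinone.

2. Step 15.
- What may go wrong: the prenyl alkene degrades by oxidation or acid before the deactivated ring A is consumed. Alternatively, the second stage over-reduces the nucleus and the ester is lost reductively.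
- Fallback (sets out from 21, returns at 28): the two rings exchange roles, so that a milder oxidant suffices, and the ester is attached last.
  - Reductive acetylation of 21 (Zn, Ac2O, NaOAc) gives 2-[(1R)-1-(tert-butyldimethylsilyloxy)-4-methylpent-3-enyl]-5,8-dimethoxynaphthalene-1,4-diyl diacetate F4.
  - (NH4)2Ce(NO3)6 in MeCN/H2O at 0 °C oxidises the still electron-rich dimethoxy ring to 6-[(1R)-1-(tert-butyldimethylsilyloxy)-4-methylpent-3-enyl]-5,8-dioxo-5,8-dihydronaphthalene-1,4-diyl diacetate F5.
  - K2CO3 in MeOH at 0 °C under argon removes both aryl acetates to give 2-[(1R)-1-(tert-butyldimethylsilyloxy)-4-methylpent-3-enyl]-5,8-dihydroxynaphthalene-1,4-dione F6.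
  - HF·pyridine liberates 5,8-dihydroxy-2-[(1R)-1-hydroxy-4-methylpent-3-enyl]naphthalene-1,4-dione F7.
  - Steglich esterification of F7 with 25 (DCC, DMAP, CH2Cl2, 0 °C) should acylate only O1′, because the peri phenols are tied up in hydrogen bonds to the quinone carbonyls. This gives 28.

3. Step 7.
- What may go wrong: protodestannylation in the acidic methanol outruns tin-to-palladium transfer at the hindered trisubstituted alkenylstannane.
- Fallback (sets out from 12, returns at 13): the oxidative process is replaced by a halide-based carbonylation on zerovalent palladium.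
  - Iododestannylation of 12 with I2 in CH2Cl2 at −78 → 0 °C proceeds with retention. It gives (2Z,4R)-1-(2,5-dimethoxyphenyl)-3-iodo-7-methylocta-2,6-dien-4-ol F8.
  - Carbonylation of F8 (Pd(PPh3)4, CO at 1 atm, Et3N, MeOH/DMF, 50 °C) gives ester 13 with the same geometry.

Further compounds
F1 | step 10 | (3R)-3-(tert-butyldimethylsilyloxy)-6-methylhept-5-en-1-yne | CC(C)(C)[Si](C)(C)O[C@H](CC=C(C)C)C#C
F2 | step 10 | pentacarbonyl[(2,5-dimethoxyphenyl)(methoxy)carbene]chromium | COC(c1cc(OC)ccc1OC)=[Cr](=C=O)(=C=O)(=C=O)(=C=O)=C=O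
F3 | step 10 | 2-[(1R)-1-(tert-butyldimethylsilyloxy)-4-methylpent-3-enyl]-4,5,8-trimethoxynaphthalen-1-ol | CC(C)(C)[Si](C)(C)O[C@H](CC=C(C)C)c1cc(OC)c2c(OC)ccc(OC)c2c1O
F4 | step 15 | 2-[(1R)-1-(tert-butyldimethylsilyloxy)-4-methylpent-3-enyl]-5,8-dimethoxynaphthalene-1,4-diyl diacetate | CC(C)(C)[Si](C)(C)O[C@H](CC=C(C)C)c1cc(OC(C)=O)c2c(OC)ccc(OC)c2c1OC(C)=O
F5 | step 15 | 6-[(1R)-1-(tert-butyldimethylsilyloxy)-4-methylpent-3-enyl]-5,8-dioxo-5,8-dihydronaphthalene-1,4-diyl diacetate | CC(C)(C)[Si](C)(C)O[C@H](CC=C(C)C)c1cc(OC(C)=O)c2C(=O)C=CC(=O)c2c1OC(C)=O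
F6 | step 15 | 2-[(1R)-1-(tert-butyldimethylsilyloxy)-4-methylpent-3-enyl]-5,8-dihydroxynaphthalene-1,4-dione | CC(C)(C)[Si](C)(C)O[C@H](CC=C(C)C)C1=CC(=O)c2c(O)ccc(O)c2C1=O
F7 | step 15 | 5,8-dihydroxy-2-[(1R)-1-hydroxy-4-methylpent-3-enyl]naphthalene-1,4-dione | O[C@H](CC=C(C)C)C1=CC(=O)c2c(O)ccc(O)c2C1=O
F8 | step 7 | (2Z,4R)-1-(2,5-dimethoxyphenyl)-3-iodo-7-methylocta-2,6-dien-4-ol | O[C@H](CC=C(C)C)/C(I)=C/Cc1cc(OC)ccc1OC
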